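**Strategy**

Ring numbering: C1 is the quaternary carbon carrying the chlorovinyl arm, C2 and C4 are the CHBr carbons, C5 is C(CH3)Cl and C6 the ring CH2 between C1 and C5. The cyclohexane is closed at C5–C6. C5 is a tertiary chloride two bonds from C1, whose chlorovinyl arm is a masked carboxyl carbon, so C5–C6 is the bond of a radical conjugate addition. Iron-hydride hydrogen-atom transfer to an acyclic 2-chloroalkene gives an α-chloro radical that cyclises 6-endo onto a tethered α-methylene-β-lactone: ring, C–Cl bond and C5 stereocentre arise in one operation. The β-lactone then fixes the C1 methylation and releases the C2 bromide by invertive opening.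

Key step: step 7

Remark: in the Why lines C1–C6 always mean these target positions, also in intermediates named with their own locants. The ligand enantiomer in step 1 and the cinchona catalyst in step 4 are assumed to be the ones that lead to the stated configurations.

**Route**

Step 1
Reactants: 1 2-chloroprop-2-en-1-ol; 2 allyl acetate
Product: 4 (3R)-2-chlorohexa-1,5-dien-3-ol, via 2-chloroprop-2-enal 3 (not isolated)
Conditions: [Ir(cod)Cl]2 (2.5 mol%), Cl,MeO-BIPHEP (5 mol%, enantiomer chosen for the 3R alcohol), 4-chloro-3-nitrobenzoic acid (10 mol%), Cs2CO3 (20 mol%), allyl acetate (excess), THF, 100 °C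
Reagents that add atoms: none
Why: Iridium-catalysed transfer-hydrogenative carbonyl allylation from the alcohol oxidation level; the alcohol is dehydrogenated to the enal in the flask and the chiral allyliridium complex adds through a closed chair transition state, so the ligand sets the C4 carbinol as R.

Step 2
Reactants: 4 (3R)-2-chlorohexa-1,5-dien-3-ol
Product: 5 tert-butyl{[(3R)-2-chlorohexa-1,5-dien-3-yl]oxy}dimethylsilane
Conditions: TBSCl, imidazole, DMF, 0 °C to rt
Reagents that add atoms: tert-butyldimethylsilyl chloride, CC(C)(C)[Si](C)(C)Cl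
Why: Standard silylation of a secondary alcohol; the silyl ether later prevents δ-lactonisation and biases the radical ring closure.

Step 3
Reactants: 5 tert-butyl{[(3R)-2-chlorohexa-1,5-dien-3-yl]oxy}dimethylsilane
Product: 6 (3R)-3-[(tert-butyldimethylsilyl)oxy]-4-chloropent-4-enal
Conditions: K2OsO4·2H2O (2 mol%), NaIO4, 2,6-lutidine, dioxane/H2O, rt
Reagents that add atoms: sodium periodate, [Na+].[O-]I(=O)(=O)=O
Why: Lemieux–Johnson oxidative cleavage; the terminal vinyl group should be dihydroxylated much faster than the electron-poor 2-chloroalkene, and the stereocentre is not touched.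

Step 4
Reactants: 6 (3R)-3-[(tert-butyldimethylsilyl)oxy]-4-chloropent-4-enal; 7 1,1,1,3,3,3-hexafluoropropan-2-yl prop-2-enoate
Product: 8 1,1,1,3,3,3-hexafluoropropan-2-yl (3R,5R)-5-[(tert-butyldimethylsilyl)oxy]-6-chloro-3-hydroxy-2-methylidenehept-6-enoate
Conditions: β-isocupreidine (10 mol%), DMF, −55 °C
Reagents that add atoms: none
Why: Catalytic asymmetric Morita–Baylis–Hillman reaction; the cinchona-derived amine with its phenolic hydrogen-bond donor should set the new carbinol (C2) as R under catalyst control, giving the anti 1,3-dioxygenated chain.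

Step 5
Reactants: 8 1,1,1,3,3,3-hexafluoropropan-2-yl (3R,5R)-5-[(tert-butyldimethylsilyl)oxy]-6-chloro-3-hydroxy-2-methylidenehept-6-enoate
Product: 9 (3R,5R)-5-[(tert-butyldimethylsilyl)oxy]-6-chloro-3-hydroxy-2-methylidenehept-6-enoic acid
Conditions: LiOH, THF/H2O, 0 °C; then 1 M HCl
Reagents that add atoms: lithium hydroxide, [Li+].[OH-]
Why: Saponification of an activated ester under mild conditions that should leave the silyl ether and both alkenes intact.

Step 6
Reactants: 9 (3R,5R)-5-[(tert-butyldimethylsilyl)oxy]-6-chloro-3-hydroxy-2-methylidenehept-6-enoic acid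
Product: 10 (4R)-4-{(2R)-2-[(tert-butyldimethylsilyl)oxy]-3-chlorobut-3-en-1-yl}-3-methylideneoxetan-2-one
Conditions: PhSO2Cl, pyridine, 0 °C
Reagents that add atoms: none
Why: β-Lactonisation by carboxyl activation (mixed sulfonic anhydride, hydroxyl attacks the acyl carbon), which retains the carbinol configuration and is an established way from Morita–Baylis–Hillman acids to α-methylene-β-lactones.

Step 7
Reactants: 10 (4R)-4-{(2R)-2-[(tert-butyldimethylsilyl)oxy]-3-chlorobut-3-en-1-yl}-3-methylideneoxetan-2-one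
Product: 11 (1S,3R,4R,6R)-4-[(tert-butyldimethylsilyl)oxy]-3-chloro-3-methyl-7-oxabicyclo[4.2.0]octan-8-one
Conditions: Fe(acac)3 (0.3 equiv), PhSiH3 (2.5 equiv), EtOH (5 equiv), THF, rt
Reagents that add atoms: none
Why: The iron hydride formed from Fe(acac)3 and PhSiH3 transfers a hydrogen atom to the CH2 terminus of the 2-chloroalkene, the tertiary α-chloroalkyl radical at C5 adds to the exocyclic CH2 (C6) of the α-methylene-β-lactone, and the lactone α-radical is reduced by divalent iron and protonated by ethanol. The closest known reaction type is the metal-hydride hydrogen-atom-transfer reductive coupling of heteroatom-substituted donor alkenes, 2-haloalkenes included, with acrylate acceptors (a Giese addition), run here intramolecularly. The ring closes in the 6-endo-trig radical mode, secured by polarity and sterics because the radical attacks the unsubstituted β-carbon of the acrylate unit and not its fully substituted α-carbon (5-exo). The C5 stereocentre should be set in a chair-like transition state in which the planar lactone holds the C2–O bond equatorial, the C4 silyloxy group is therefore axial, and the radical carbon places CH3 equatorial and Cl axial, anti to the C4–O dipole; the ring-fusion hydrogen at C1 enters cis and is replaced in step 8. The step needs chemoselective hydrogen-atom transfer to the chloroalkene over the electron-poor acceptor, and it needs a β-substituent on the radical that cannot fragment, which the silyloxy group provides and a bromide would not, hence both bromides are introduced later.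

Step 8
Reactants: 11 (1S,3R,4R,6R)-4-[(tert-butyldimethylsilyl)oxy]-3-chloro-3-methyl-7-oxabicyclo[4.2.0]octan-8-one
Product: 12 (1S,3R,4R,6R)-4-[(tert-butyldimethylsilyl)oxy]-3-chloro-1,3-dimethyl-7-oxabicyclo[4.2.0]octan-8-one
Conditions: LDA, THF, −78 °C; MeI, DMPU, −78 to −40 °C
Reagents that add atoms: iodomethane, CI
Why: Alkylation of a β-lactone enolate; methyl iodide should attack the face anti to the ring CH2 (C3) on the neighbouring C–O carbon, the only approach that keeps the cis ring fusion, which sets the quaternary C1 with CH3 trans to the lactone oxygen.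

Step 9
Reactants: 12 (1S,3R,4R,6R)-4-[(tert-butyldimethylsilyl)oxy]-3-chloro-1,3-dimethyl-7-oxabicyclo[4.2.0]octan-8-one
Product: 13 (1R,2S,4R,5R)-2-bromo-4-[(tert-butyldimethylsilyl)oxy]-5-chloro-1,5-dimethylcyclohexane-1-carboxylic acid
Conditions: MgBr2·OEt2, Et2O, 0 °C to rt; then 1 M HCl
Reagents that add atoms: magnesium bromide diethyl etherate, [Mg+2].[Br-].[Br-].CCOCC
Why: Strain-driven alkyl–oxygen cleavage of the β-lactone by bromide is an invertive SN2 substitution, so the neopentyl secondary bromide at C2 should be installed trans to the carboxyl carbon and cis to the C1 methyl without a free cation.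

Step 10
Reactants: 13 (1R,2S,4R,5R)-2-bromo-4-[(tert-butyldimethylsilyl)oxy]-5-chloro-1,5-dimethylcyclohexane-1-carboxylic acid
Product: 14 {(1R,2S,4R,5R)-2-bromo-4-[(tert-butyldimethylsilyl)oxy]-5-chloro-1,5-dimethylcyclohexyl}methanol
Conditions: BH3·SMe2, THF, 0 °C to rt; aqueous work-up
Reagents that add atoms: none
Why: Borane reduction of a free carboxylic acid through the acyloxyborane, chemoselective in the presence of alkyl bromide, alkyl chloride and silyl ether.

Step 11
Reactants: 14 {(1R,2S,4R,5R)-2-bromo-4-[(tert-butyldimethylsilyl)oxy]-5-chloro-1,5-dimethylcyclohexyl}methanol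
Product: 15 (1R,2S,4R,5R)-2-bromo-4-[(tert-butyldimethylsilyl)oxy]-5-chloro-1,5-dimethylcyclohexane-1-carbaldehyde
Conditions: Dess–Martin periodinane, NaHCO3, CH2Cl2, 0 °C to rt
Reagents that add atoms: none
Why: Dess–Martin oxidation of a neopentyl primary alcohol; the aldehyde has no α-hydrogen, so neither epimerisation nor enolate-driven loss of the β-bromide is possible.

Step 12
Reactants: 15 (1R,2S,4R,5R)-2-bromo-4-[(tert-butyldimethylsilyl)oxy]-5-chloro-1,5-dimethylcyclohexane-1-carbaldehyde
Product: 16 tert-butyl{[(1R,2R,4R,5S)-5-bromo-2-chloro-4-[(E)-2-chloroethenyl]-2,4-dimethylcyclohexyl]oxy}dimethylsilane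
Conditions: CrCl2 (8 equiv), CHCl3, THF, 65 °C
Reagents that add atoms: chloroform, ClC(Cl)Cl
Why: Takai–Utimoto olefination; the geminal dichromium species from CHCl3 adds to the aldehyde and anti-elimination should give the (E)-chloroalkene, with unactivated alkyl halides tolerated.

Step 13
Reactants: 16 tert-butyl{[(1R,2R,4R,5S)-5-bromo-2-chloro-4-[(E)-2-chloroethenyl]-2,4-dimethylcyclohexyl]oxy}dimethylsilane
Product: 17 (1R,2R,4R,5S)-5-bromo-2-chloro-4-[(E)-2-chloroethenyl]-2,4-dimethylcyclohexan-1-ol
Conditions: HF·pyridine, pyridine, THF, 0 °C to rt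
Reagents that add atoms: none
Why: Buffered fluoride desilylation, chosen because it lacks the basicity that could eliminate HBr.

Step 14
Reactants: 17 (1R,2R,4R,5S)-5-bromo-2-chloro-4-[(E)-2-chloroethenyl]-2,4-dimethylcyclohexan-1-ol
Product: 18 (1R,2S,4S,5R)-2,4-dibromo-5-chloro-1-[(E)-2-chloroethenyl]-1,5-dimethylcyclohexane
Conditions: PPh3, CBr4, CH2Cl2, 0 °C to rt
Reagents that add atoms: carbon tetrabromide, BrC(Br)(Br)Br
Why: Appel reaction; bromide displaces the alkoxyphosphonium group with inversion (SN2), which should turn the C4 alcohol trans to the tertiary chloride into the bromide cis to it.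

**Compound list**

1 | 2-chloroprop-2-en-1-ol | C=C(Cl)CO | starting material
2 | allyl acetate | CC(=O)OCC=C | starting material
3 | 2-chloroprop-2-enal | C=C(Cl)C=O | intermediate
4 | (3R)-2-chlorohexa-1,5-dien-3-ol | C=C(Cl)[C@H](O)CC=C | intermediate
5 | tert-butyl{[(3R)-2-chlorohexa-1,5-dien-3-yl]oxy}dimethylsilane | C=C(Cl)[C@H](O[Si](C)(C)C(C)(C)C)CC=C | intermediate
6 | (3R)-3-[(tert-butyldimethylsilyl)oxy]-4-chloropent-4-enal | C=C(Cl)[C@H](O[Si](C)(C)C(C)(C)C)CC=O | intermediate
7 | 1,1,1,3,3,3-hexafluoropropan-2-yl prop-2-enoate | C=CC(=O)OC(C(F)(F)F)C(F)(F)F | starting material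
8 | 1,1,1,3,3,3-hexafluoropropan-2-yl (3R,5R)-5-[(tert-butyldimethylsilyl)oxy]-6-chloro-3-hydroxy-2-methylidenehept-6-enoate | C=C(Cl)[C@H](O[Si](C)(C)C(C)(C)C)C[C@@H](O)C(=C)C(=O)OC(C(F)(F)F)C(F)(F)F | intermediate
9 | (3R,5R)-5-[(tert-butyldimethylsilyl)oxy]-6-chloro-3-hydroxy-2-methylidenehept-6-enoic acid | C=C(Cl)[C@H](O[Si](C)(C)C(C)(C)C)C[C@@H](O)C(=C)C(=O)O | intermediate
10 | (4R)-4-{(2R)-2-[(tert-butyldimethylsilyl)oxy]-3-chlorobut-3-en-1-yl}-3-methylideneoxetan-2-one | C=C(Cl)[C@H](O[Si](C)(C)C(C)(C)C)C[C@H]1OC(=O)C1=C | intermediate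
11 | (1S,3R,4R,6R)-4-[(tert-butyldimethylsilyl)oxy]-3-chloro-3-methyl-7-oxabicyclo[4.2.0]octan-8-one | [C@H]12C[C@@](C)(Cl)[C@H](O[Si](C)(C)C(C)(C)C)C[C@H]1OC2=O | intermediate
12 | (1S,3R,4R,6R)-4-[(tert-butyldimethylsilyl)oxy]-3-chloro-1,3-dimethyl-7-oxabicyclo[4.2.0]octan-8-one | C[C@]12C[C@@](C)(Cl)[C@H](O[Si](C)(C)C(C)(C)C)C[C@H]1OC2=O | intermediate
13 | (1R,2S,4R,5R)-2-bromo-4-[(tert-butyldimethylsilyl)oxy]-5-chloro-1,5-dimethylcyclohexane-1-carboxylic acid | C[C@]1(C(=O)O)C[C@@](C)(Cl)[C@H](O[Si](C)(C)C(C)(C)C)C[C@@H]1Br | intermediate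
14 | {(1R,2S,4R,5R)-2-bromo-4-[(tert-butyldimethylsilyl)oxy]-5-chloro-1,5-dimethylcyclohexyl}methanol | C[C@]1(CO)C[C@@](C)(Cl)[C@H](O[Si](C)(C)C(C)(C)C)C[C@@H]1Br | intermediate
15 | (1R,2S,4R,5R)-2-bromo-4-[(tert-butyldimethylsilyl)oxy]-5-chloro-1,5-dimethylcyclohexane-1-carbaldehyde | C[C@]1(C=O)C[C@@](C)(Cl)[C@H](O[Si](C)(C)C(C)(C)C)C[C@@H]1Br | intermediate
16 | tert-butyl{[(1R,2R,4R,5S)-5-bromo-2-chloro-4-[(E)-2-chloroethenyl]-2,4-dimethylcyclohexyl]oxy}dimethylsilane | C[C@]1(/C=C/Cl)C[C@@](C)(Cl)[C@H](O[Si](C)(C)C(C)(C)C)C[C@@H]1Br | intermediate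
17 | (1R,2R,4R,5S)-5-bromo-2-chloro-4-[(E)-2-chloroethenyl]-2,4-dimethylcyclohexan-1-ol | C[C@]1(/C=C/Cl)C[C@@](C)(Cl)[C@H](O)C[C@@H]1Br | intermediate
18 | (1R,2S,4S,5R)-2,4-dibromo-5-chloro-1-[(E)-2-chloroethenyl]-1,5-dimethylcyclohexane | C[C@]1(/C=C/Cl)C[C@@](C)(Cl)[C@@H](Br)C[C@@H]1Br | target

**Count and risks**

Total step count: 14. Longest linear sequence: 14 steps (1 to 18; 2 and 7 are purchased).

Steps most likely to fail:

Step 14. The axial tertiary chloride is anti-periplanar to the leaving group, so chloronium participation (retention or halogen migration) and elimination may compete with the invertive displacement. The fallback sets out from 17. Dess–Martin oxidation gives (2R,4R,5S)-5-bromo-2-chloro-4-[(E)-2-chloroethenyl]-2,4-dimethylcyclohexan-1-one F1. Reduction with NaBH4 and CeCl3·7H2O in MeOH at −78 °C, with hydride attack anti to the axial C–Cl bond, should give the epimeric alcohol (1S,2R,4R,5S)-5-bromo-2-chloro-4-[(E)-2-chloroethenyl]-2,4-dimethylcyclohexan-1-ol F2, in which the chloride is gauche to the C–O bond and cannot participate. Quinoline-8-sulfonyl chloride with DMAP gives the chelating sulfonate (1S,2R,4R,5S)-5-bromo-2-chloro-4-[(E)-2-chloroethenyl]-2,4-dimethylcyclohexyl quinoline-8-sulfonate F3. TiBr4 in CH2Cl2 at −78 °C then delivers bromide from the sulfonate-bound tetravalent titanium on the front side (stereoretentive substitution with a nucleophile-assisting leaving group) and comes back to the route at 18.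

Step 9. Lewis-acid ionisation of the C–O bond with 1,2-shift of a C1 substituent (ring expansion to a γ-lactone) or decarboxylative fragmentation may outrun bromide attack at the hindered carbon. The fallback sets out from 12. Aminolysis with MeNH(OMe)·HCl and AlMe3 opens the lactone at the acyl carbon to (1S,2R,4R,5R)-4-[(tert-butyldimethylsilyl)oxy]-5-chloro-2-hydroxy-N-methoxy-N,1,5-trimethylcyclohexane-1-carboxamide F4. Appel bromination with CBr4 and tri-n-octylphosphine, conditions used for hindered secondary alcohols, should give with inversion (1R,2S,4R,5R)-2-bromo-4-[(tert-butyldimethylsilyl)oxy]-5-chloro-N-methoxy-N,1,5-trimethylcyclohexane-1-carboxamide F5. DIBAL-H at −78 °C reduces the Weinreb amide and comes back to the route at 15, so steps 10 and 11 are not needed.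

Step 7. Hydrogen-atom transfer to the strained methylene lactone, or its ethanolysis or oligomerisation, may consume 10 before the chloroalkene radical forms, and facial selectivity at C5 may be low. The fallback sets out from 8. Transesterification (MeOH, Et3N) gives methyl (3R,5R)-5-[(tert-butyldimethylsilyl)oxy]-6-chloro-3-hydroxy-2-methylidenehept-6-enoate F6. The same Fe(acac)3/PhSiH3 cyclisation on this unstrained acrylate, with the free hydroxyl equatorial in the chair, should give methyl (2R,4R,5R)-4-[(tert-butyldimethylsilyl)oxy]-5-chloro-2-hydroxy-5-methylcyclohexane-1-carboxylate F7 (both C1 epimers). Fráter–Seebach alkylation of its dianion (LDA 2.2 equiv, MeI) introduces the C1 methyl anti to the alkoxide and gives methyl (1S,2R,4R,5R)-4-[(tert-butyldimethylsilyl)oxy]-5-chloro-2-hydroxy-1,5-dimethylcyclohexane-1-carboxylate F8. Saponification with LiOH gives (1S,2R,4R,5R)-4-[(tert-butyldimethylsilyl)oxy]-5-chloro-2-hydroxy-1,5-dimethylcyclohexane-1-carboxylic acid F9, and PhSO2Cl/pyridine lactonisation comes back to the route at 12.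

Further compounds
F1 | step 14 | (2R,4R,5S)-5-bromo-2-chloro-4-[(E)-2-chloroethenyl]-2,4-dimethylcyclohexan-1-one | C[C@]1(/C=C/Cl)C[C@@](C)(Cl)C(=O)C[C@@H]1Br
F2 | step 14 | (1S,2R,4R,5S)-5-bromo-2-chloro-4-[(E)-2-chloroethenyl]-2,4-dimethylcyclohexan-1-ol | C[C@]1(/C=C/Cl)C[C@@](C)(Cl)[C@@H](O)C[C@@H]1Br
F3 | step 14 | (1S,2R,4R,5S)-5-bromo-2-chloro-4-[(E)-2-chloroethenyl]-2,4-dimethylcyclohexyl quinoline-8-sulfonate | C[C@]1(/C=C/Cl)C[C@@](C)(Cl)[C@@H](OS(=O)(=O)c2cccc3cccnc23)C[C@@H]1Br
F4 | step 9 | (1S,2R,4R,5R)-4-[(tert-butyldimethylsilyl)oxy]-5-chloro-2-hydroxy-N-methoxy-N,1,5-trimethylcyclohexane-1-carboxamide | CON(C)C(=O)[C@@]1(C)C[C@@](C)(Cl)[C@H](O[Si](C)(C)C(C)(C)C)C[C@H]1O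
F5 | step 9 | (1R,2S,4R,5R)-2-bromo-4-[(tert-butyldimethylsilyl)oxy]-5-chloro-N-methoxy-N,1,5-trimethylcyclohexane-1-carboxamide | CON(C)C(=O)[C@@]1(C)C[C@@](C)(Cl)[C@H](O[Si](C)(C)C(C)(C)C)C[C@@H]1Br
F6 | step 7 | methyl (3R,5R)-5-[(tert-butyldimethylsilyl)oxy]-6-chloro-3-hydroxy-2-methylidenehept-6-enoate | C=C(Cl)[C@H](O[Si](C)(C)C(C)(C)C)C[C@@H](O)C(=C)C(=O)OC
F7 | step 7 | methyl (2R,4R,5R)-4-[(tert-butyldimethylsilyl)oxy]-5-chloro-2-hydroxy-5-methylcyclohexane-1-carboxylate | COC(=O)C1C[C@@](C)(Cl)[C@H](O[Si](C)(C)C(C)(C)C)C[C@H]1O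
F8 | step 7 | methyl (1S,2R,4R,5R)-4-[(tert-butyldimethylsilyl)oxy]-5-chloro-2-hydroxy-1,5-dimethylcyclohexane-1-carboxylate | COC(=O)[C@@]1(C)C[C@@](C)(Cl)[C@H](O[Si](C)(C)C(C)(C)C)C[C@H]1O
F9 | step 7 | (1S,2R,4R,5R)-4-[(tert-butyldimethylsilyl)oxy]-5-chloro-2-hydroxy-1,5-dimethylcyclohexane-1-carboxylic acid | OC(=O)[C@@]1(C)C[C@@](C)(Cl)[C@H](O[Si](C)(C)C(C)(C)C)C[C@H]1O
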